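**Plan**

- Retrosynthesis: the two phenols are carried as benzyl ethers and the C3=C4 alkene is traced back to a C4 ketone. Ring B is then cut at C2–C3, and the open chain is cut at C1–C8a into a cis-aryl epoxide and an ortho-metallated propiophenone ketal, both from O-benzylsyringaldehyde.
- Enabling feature: with C4 as a ketone on ring A (at C4a), C3 is an enolisable α-carbon. C2, its future ring neighbour, is a methyl-bearing carbinol carbon tethered through C1 to C8a, so nucleophile and leaving group sit 1,6 across the ortho positions of ring A.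
- Forward order: the two aryl fragments are joined at C1–C8a by epoxide arylation. Ring B, the only ring made, closes at C2–C3 as a 1-tetralone, followed by reduction, dehydration and debenzylation.
- Stereochemistry: Jacobsen epoxidation of the (Z)-propenylarene fixes the absolute configuration. C1 is set by inversion in the epoxide opening and C2 by inversion in the ring closure, which gives the cis (1S,2S) pair. The transient C3 centre is erased by dehydration.

Key step: step 10

Remark: locants C1–C8a are those of the 1,2-dihydronaphthalene core (C1 aryl-bearing, C2 and C3 methyl-bearing, C4 the alkene CH). The facial sense of the (S,S)-manganese salen catalyst is assumed from the cis-β-methylstyrene and indene series; the (R,R)-catalyst would be used if the sense proved reversed for this arene.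

**Route**

Step 1
Reactants: 1 syringaldehyde
Product: 2 4-(benzyloxy)-3,5-dimethoxybenzaldehyde
Conditions: BnBr, K2CO3, DMF, 60 °C
Reagents that add atoms: benzyl bromide, BrCc1ccccc1
Why: Williamson etherification of the phenoxide gives a benzyl ether that should survive the organometallic, acidic and enolate steps and serves both fragments.

Step 2
Reactants: 2 4-(benzyloxy)-3,5-dimethoxybenzaldehyde; 3 ethyltriphenylphosphonium bromide
Product: 5 2-(benzyloxy)-1,3-dimethoxy-5-[(Z)-prop-1-en-1-yl]benzene, via ethylidenetriphenylphosphorane 4 (not isolated)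
Conditions: NaN(SiMe3)2, THF, 0 °C; then 2, −78 °C → rt
Reagents that add atoms: none
Why: Wittig olefination with a non-stabilised ylide under lithium-free conditions should favour the (Z)-alkene through the kinetic cis-oxaphosphetane; residual (E)-isomer would be removed on AgNO3-impregnated silica or later as the trans-epoxide.

Step 3
Reactants: 5 2-(benzyloxy)-1,3-dimethoxy-5-[(Z)-prop-1-en-1-yl]benzene
Product: 6 (2R,3S)-3-[4-(benzyloxy)-3,5-dimethoxyphenyl]-2-methyloxirane
Conditions: (S,S)-(salen)MnCl [salen = N,N'-bis(3,5-di-tert-butylsalicylidene)-1,2-cyclohexanediaminate] (5 mol %), 4-phenylpyridine N-oxide (20 mol %), aq. NaOCl (pH 11.3, Na2HPO4), CH2Cl2, 0 °C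
Reagents that add atoms: sodium hypochlorite, [Na+].[O-]Cl
Why: Jacobsen–Katsuki epoxidation works best on conjugated cis-disubstituted alkenes, and the (S,S)-catalyst is expected to deliver oxygen to the face that gives the (2R,3S)-cis-epoxide, which sets both stereocentres of the diad; any trans-epoxide from bond rotation in the radical intermediate would be separated on Et3N-deactivated silica.

Step 4
Reactants: 2 4-(benzyloxy)-3,5-dimethoxybenzaldehyde
Product: 7 4-(benzyloxy)-2-bromo-3,5-dimethoxybenzaldehyde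
Conditions: NBS (1.05 equiv), DMF, rt, dark
Reagents that add atoms: N-bromosuccinimide, O=C1CCC(=O)N1Br
Why: Electrophilic aromatic bromination can only occur at the two equivalent free positions, each ortho and para to a methoxy group, and the unactivated benzyl ring should not compete.

Step 5
Reactants: 7 4-(benzyloxy)-2-bromo-3,5-dimethoxybenzaldehyde; 8 ethylmagnesium bromide
Product: 9 1-[4-(benzyloxy)-2-bromo-3,5-dimethoxyphenyl]propan-1-ol (racemic)
Conditions: EtMgBr, THF, −78 → 0 °C; aq. NH4Cl
Reagents that add atoms: none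
Why: Grignard 1,2-addition to the aldehyde is far faster at low temperature than halogen–magnesium exchange at the aryl bromide, and the racemic carbinol centre is removed in the next step.

Step 6
Reactants: 9 1-[4-(benzyloxy)-2-bromo-3,5-dimethoxyphenyl]propan-1-ol
Product: 10 1-[4-(benzyloxy)-2-bromo-3,5-dimethoxyphenyl]propan-1-one
Conditions: Dess–Martin periodinane, CH2Cl2, rt
Reagents that add atoms: none
Why: Dess–Martin oxidation converts the secondary benzylic alcohol into the aryl ethyl ketone under neutral conditions that leave the aryl bromide and the ethers untouched.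

Step 7
Reactants: 10 1-[4-(benzyloxy)-2-bromo-3,5-dimethoxyphenyl]propan-1-one
Product: 11 2-[4-(benzyloxy)-2-bromo-3,5-dimethoxyphenyl]-2-ethyl-1,3-dioxolane
Conditions: HOCH2CH2OH, TsOH·H2O (cat.), toluene, reflux, Dean–Stark
Reagents that add atoms: ethylene glycol, OCCO
Why: Acid-catalysed ketalisation with azeotropic water removal masks the ketone as a dioxolane so that the same ring can later carry a carbon–magnesium bond.

Step 8
Reactants: 11 2-[4-(benzyloxy)-2-bromo-3,5-dimethoxyphenyl]-2-ethyl-1,3-dioxolane; 6 (2R,3S)-3-[4-(benzyloxy)-3,5-dimethoxyphenyl]-2-methyloxirane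
Product: 14 1-{4-(benzyloxy)-2-[(1S,2R)-1-[4-(benzyloxy)-3,5-dimethoxyphenyl]-2-hydroxypropyl]-3,5-dimethoxyphenyl}propan-1-one, via aryl Grignard reagent 12 (not isolated), via ketal alcohol 13 (not isolated)
Conditions: Mg, LiCl, THF, rt; CuI (10 mol %), then 6, −30 → 0 °C; then 2 M aq. HCl, THF, rt
Reagents that add atoms: water, O
Why: Magnesium insertion gives the ortho-chelated aryl Grignard reagent, whose copper-catalysed SN2 opening of the aryl epoxide should occur at the electronically activated benzylic carbon anti to the C–O bond, so that C1 is set with inversion while C2 keeps the epoxide configuration; the acidic work-up then hydrolyses the dioxolane.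

Step 9
Reactants: 14 1-{4-(benzyloxy)-2-[(1S,2R)-1-[4-(benzyloxy)-3,5-dimethoxyphenyl]-2-hydroxypropyl]-3,5-dimethoxyphenyl}propan-1-one
Product: 15 (1S,2R)-1-[3-(benzyloxy)-2,4-dimethoxy-6-propanoylphenyl]-1-[4-(benzyloxy)-3,5-dimethoxyphenyl]propan-2-yl methanesulfonate
Conditions: MsCl, Et3N, CH2Cl2, −10 → 0 °C
Reagents that add atoms: methanesulfonyl chloride, CS(=O)(=O)Cl
Why: O-sulfonylation of the secondary alcohol leaves the C2–O bond intact and so retains configuration; the keto mesylate would be kept cold and used at once to forestall participation by the carbonyl oxygen or the neighbouring aryl groups.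

Step 10
Reactants: 15 (1S,2R)-1-[3-(benzyloxy)-2,4-dimethoxy-6-propanoylphenyl]-1-[4-(benzyloxy)-3,5-dimethoxyphenyl]propan-2-yl methanesulfonate
Product: 17 (3S,4S)-6-(benzyloxy)-4-[4-(benzyloxy)-3,5-dimethoxyphenyl]-5,7-dimethoxy-2,3-dimethyl-3,4-dihydronaphthalen-1(2H)-one (both C2 epimers), via potassium enolate 16 (not isolated)
Conditions: KN(SiMe3)2 (1.05 equiv), THF–toluene, −78 → 0 °C
Reagents that add atoms: none
Why: KN(SiMe3)2 removes a proton from the propionyl CH2 group, the only enolisable site, and the enolate carbon (target C3) displaces the mesylate at target C2 from the rear in an intramolecular SN2 reaction. The closest known reaction type is the base-mediated cyclisation of keto sulfonates, that is, intramolecular alkylation of a ketone enolate by a secondary sulfonate. Ring B closes in the 6-(enolendo)-exo-tet mode, the ortho-substituted aryl enolate being twisted out of the plane of ring A so that the C3 lobe lies over C2. C2 is inverted stereospecifically, which turns the (1S,2R) open-chain diad into the cis (1S,2S) relation of the target, whereas the new α-centre forms without control and is harmless because it becomes sp2 in step 12. The step needs substitution to beat E2 loss of the doubly benzylic C1–H and carbon attack to beat oxygen attack (which would give a 1-ethylidene-isochromane). Complete enolisation at −78 °C with one equivalent of hindered base leaves no free base, the 1,6-ortho tether gives closure a high effective molarity, and the twisted contact-ion-pair enolate in a weakly polar medium should react at carbon.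

Step 11
Reactants: 17 (3S,4S)-6-(benzyloxy)-4-[4-(benzyloxy)-3,5-dimethoxyphenyl]-5,7-dimethoxy-2,3-dimethyl-3,4-dihydronaphthalen-1(2H)-one
Product: 18 (3S,4S)-6-(benzyloxy)-4-[4-(benzyloxy)-3,5-dimethoxyphenyl]-5,7-dimethoxy-2,3-dimethyl-1,2,3,4-tetrahydronaphthalen-1-ol (mixture at C1 and C2)
Conditions: NaBH4, MeOH–THF, 0 °C → rt
Reagents that add atoms: none
Why: Borohydride reduction of the aryl ketone gives the benzylic alcohol, and the configurations at the carbinol carbon and its methyl-bearing neighbour do not matter because both carbons become sp2.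

Step 12
Reactants: 18 (3S,4S)-6-(benzyloxy)-4-[4-(benzyloxy)-3,5-dimethoxyphenyl]-5,7-dimethoxy-2,3-dimethyl-1,2,3,4-tetrahydronaphthalen-1-ol
Product: 19 (1S,2S)-7-(benzyloxy)-1-[4-(benzyloxy)-3,5-dimethoxyphenyl]-6,8-dimethoxy-2,3-dimethyl-1,2-dihydronaphthalene
Conditions: TsOH·H2O (cat.), toluene, 50 °C, argon
Reagents that add atoms: none
Why: Acid-catalysed E1 dehydration passes through the benzylic cation at target C4, stabilised by the para-benzyloxy group of ring A, which can only lose the C3 proton and so gives the conjugated C3=C4 alkene without touching C1 or C2.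

Step 13
Reactants: 19 (1S,2S)-7-(benzyloxy)-1-[4-(benzyloxy)-3,5-dimethoxyphenyl]-6,8-dimethoxy-2,3-dimethyl-1,2-dihydronaphthalene
Product: 20 4-[(1S,2S)-7-hydroxy-6,8-dimethoxy-2,3-dimethyl-1,2-dihydronaphthalen-1-yl]-2,6-dimethoxyphenol
Conditions: BCl3, C6HMe5, CH2Cl2, −78 °C; then MeOH
Reagents that add atoms: none
Why: Lewis-acid cleavage of aryl benzyl ethers with BCl3 at −78 °C, with pentamethylbenzene as a non-basic benzyl cation scavenger, should spare the aryl methyl ethers and, unlike hydrogenolysis, the trisubstituted alkene.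

**Compound list**

1 | syringaldehyde | COc1cc(C=O)cc(OC)c1O | starting material
2 | 4-(benzyloxy)-3,5-dimethoxybenzaldehyde | COc1cc(C=O)cc(OC)c1OCc1ccccc1 | intermediate
3 | ethyltriphenylphosphonium bromide | CC[P+](c1ccccc1)(c1ccccc1)c1ccccc1.[Br-] | starting material
4 | ethylidenetriphenylphosphorane (not isolated) | CC=P(c1ccccc1)(c1ccccc1)c1ccccc1 | intermediate
5 | 2-(benzyloxy)-1,3-dimethoxy-5-[(Z)-prop-1-en-1-yl]benzene | C/C=C\c1cc(OC)c(OCc2ccccc2)c(OC)c1 | intermediate
6 | (2R,3S)-3-[4-(benzyloxy)-3,5-dimethoxyphenyl]-2-methyloxirane (cis) | C[C@H]1O[C@H]1c1cc(OC)c(OCc2ccccc2)c(OC)c1 | intermediate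
7 | 4-(benzyloxy)-2-bromo-3,5-dimethoxybenzaldehyde | COc1cc(C=O)c(Br)c(OC)c1OCc1ccccc1 | intermediate
8 | ethylmagnesium bromide | CC[Mg]Br | starting material
9 | 1-[4-(benzyloxy)-2-bromo-3,5-dimethoxyphenyl]propan-1-ol (racemic) | CCC(O)c1cc(OC)c(OCc2ccccc2)c(OC)c1Br | intermediate
10 | 1-[4-(benzyloxy)-2-bromo-3,5-dimethoxyphenyl]propan-1-one | CCC(=O)c1cc(OC)c(OCc2ccccc2)c(OC)c1Br | intermediate
11 | 2-[4-(benzyloxy)-2-bromo-3,5-dimethoxyphenyl]-2-ethyl-1,3-dioxolane | CCC1(OCCO1)c1cc(OC)c(OCc2ccccc2)c(OC)c1Br | intermediate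
12 | [3-(benzyloxy)-6-(2-ethyl-1,3-dioxolan-2-yl)-2,4-dimethoxyphenyl]magnesium bromide (not isolated) | CCC1(OCCO1)c1cc(OC)c(OCc2ccccc2)c(OC)c1[Mg]Br | intermediate
13 | (1S,2R)-1-[3-(benzyloxy)-6-(2-ethyl-1,3-dioxolan-2-yl)-2,4-dimethoxyphenyl]-1-[4-(benzyloxy)-3,5-dimethoxyphenyl]propan-2-ol (not isolated) | CCC1(OCCO1)c1cc(OC)c(OCc2ccccc2)c(OC)c1[C@H](c1cc(OC)c(OCc2ccccc2)c(OC)c1)[C@@H](C)O | intermediate
14 | 1-{4-(benzyloxy)-2-[(1S,2R)-1-[4-(benzyloxy)-3,5-dimethoxyphenyl]-2-hydroxypropyl]-3,5-dimethoxyphenyl}propan-1-one | CCC(=O)c1cc(OC)c(OCc2ccccc2)c(OC)c1[C@H](c1cc(OC)c(OCc2ccccc2)c(OC)c1)[C@@H](C)O | intermediate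
15 | (1S,2R)-1-[3-(benzyloxy)-2,4-dimethoxy-6-propanoylphenyl]-1-[4-(benzyloxy)-3,5-dimethoxyphenyl]propan-2-yl methanesulfonate | CCC(=O)c1cc(OC)c(OCc2ccccc2)c(OC)c1[C@H](c1cc(OC)c(OCc2ccccc2)c(OC)c1)[C@@H](C)OS(C)(=O)=O | intermediate
16 | potassium (Z)-enolate of 15 (not isolated) | C/C=C(\[O-])c1cc(OC)c(OCc2ccccc2)c(OC)c1[C@H](c1cc(OC)c(OCc2ccccc2)c(OC)c1)[C@@H](C)OS(C)(=O)=O.[K+] | intermediate
17 | (3S,4S)-6-(benzyloxy)-4-[4-(benzyloxy)-3,5-dimethoxyphenyl]-5,7-dimethoxy-2,3-dimethyl-3,4-dihydronaphthalen-1(2H)-one (C2 epimers) | COc1cc([C@H]2c3c(cc(OC)c(OCc4ccccc4)c3OC)C(=O)C(C)[C@H]2C)cc(OC)c1OCc1ccccc1 | intermediate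
18 | (3S,4S)-6-(benzyloxy)-4-[4-(benzyloxy)-3,5-dimethoxyphenyl]-5,7-dimethoxy-2,3-dimethyl-1,2,3,4-tetrahydronaphthalen-1-ol (C1/C2 epimers) | COc1cc([C@H]2c3c(cc(OC)c(OCc4ccccc4)c3OC)C(O)C(C)[C@H]2C)cc(OC)c1OCc1ccccc1 | intermediate
19 | (1S,2S)-7-(benzyloxy)-1-[4-(benzyloxy)-3,5-dimethoxyphenyl]-6,8-dimethoxy-2,3-dimethyl-1,2-dihydronaphthalene | COc1cc([C@H]2c3c(cc(OC)c(OCc4ccccc4)c3OC)C=C(C)[C@H]2C)cc(OC)c1OCc1ccccc1 | intermediate
20 | 4-[(1S,2S)-7-hydroxy-6,8-dimethoxy-2,3-dimethyl-1,2-dihydronaphthalen-1-yl]-2,6-dimethoxyphenol | COc1cc([C@H]2c3c(cc(OC)c(O)c3OC)C=C(C)[C@H]2C)cc(OC)c1O | target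

**Step count and risks**

Total step count: 13. Longest linear sequence: 11 steps (steps 1, 4–13 from syringaldehyde); the epoxide branch (steps 1–3) joins at step 8.

Steps most likely to fail:

1. Step 8 (epoxide arylation). The di-ortho-substituted aryl nucleophile may attack the non-benzylic carbon, the magnesium halide may induce rearrangement of the epoxide to an aryl acetone, or an open benzylic cation may erode the inversion at C1. The fallback reverses the roles, so that the hindered ring carries the epoxide and the unhindered syringyl ring is the nucleophile. It sets out from bromo ketal 11. Suzuki–Miyaura coupling with (E)-prop-1-enylboronic acid (Pd(OAc)2, SPhos, K3PO4, toluene–water) would give 2-{4-(benzyloxy)-3,5-dimethoxy-2-[(E)-prop-1-en-1-yl]phenyl}-2-ethyl-1,3-dioxolane F1. Shi epoxidation (D-fructose-derived ketone catalyst, KHSO5, K2CO3 buffer, MeCN–dimethoxymethane, 0 °C) should give 2-{4-(benzyloxy)-3,5-dimethoxy-2-[(2R,3R)-3-methyloxiran-2-yl]phenyl}-2-ethyl-1,3-dioxolane F2; the trans-epoxide is required here because the two aryl groups at C1 exchange their roles. Benzylation of commercial 4-bromo-2,6-dimethoxyphenol gives 5-bromo-2-(benzyloxy)-1,3-dimethoxybenzene F3, and magnesium insertion gives [4-(benzyloxy)-3,5-dimethoxyphenyl]magnesium bromide F4. With CuI catalysis F4 should open F2 at the benzylic carbon with inversion to give ketal alcohol 13, and the acidic work-up returns to hydroxy ketone 14.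

2. Step 10 (ring closure). Base-induced E2 loss of methanesulfonic acid toward the 1,1-diarylpropene, or closure through the enolate oxygen, may outrun C-alkylation at the hindered secondary carbon. The fallback replaces the enolate by a metalated N,N-dimethylhydrazone, a carbon-only and more reactive nucleophile that alkylates at lower temperature. It sets out from hydroxy ketone 14. Condensation with Me2NNH2 (AcOH cat., EtOH, reflux) would give the N,N-dimethylhydrazone of hydroxy ketone 14 F5, and MsCl/Et3N the corresponding hydrazone mesylate F6. LiN(iPr)2 in THF at −78 °C would generate the lithium aza-enolate of the hydrazone mesylate F7, which should close the same C2–C3 bond with inversion to the N,N-dimethylhydrazone of tetralone 17 F8. Hydrolysis with aqueous oxalic acid returns to tetralone 17.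

3. Step 13 (debenzylation). The Lewis acid, or HCl formed from it, may trigger cationic reactions at the electron-rich styrene-type alkene or cleave a flanking methyl ether. The fallback removes the benzyl groups before the alkene exists. It sets out from tetralone 17. Hydrogenolysis (H2, Pd/C, EtOAc–EtOH, rt) would give (3S,4S)-6-hydroxy-4-(4-hydroxy-3,5-dimethoxyphenyl)-5,7-dimethoxy-2,3-dimethyl-3,4-dihydronaphthalen-1(2H)-one F9. NaBH4 in MeOH would give (3S,4S)-4-(4-hydroxy-3,5-dimethoxyphenyl)-5,7-dimethoxy-2,3-dimethyl-1,2,3,4-tetrahydronaphthalene-1,6-diol F10. Dehydration with catalytic TsOH in toluene, easy because the carbinol is para to a free phenol, leads directly to target 20.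

**Further compounds**

F1 | step 8 | 2-{4-(benzyloxy)-3,5-dimethoxy-2-[(E)-prop-1-en-1-yl]phenyl}-2-ethyl-1,3-dioxolane | C/C=C/c1c(OC)c(OCc2ccccc2)c(OC)cc1C1(CC)OCCO1
F2 | step 8 | 2-{4-(benzyloxy)-3,5-dimethoxy-2-[(2R,3R)-3-methyloxiran-2-yl]phenyl}-2-ethyl-1,3-dioxolane | C[C@H]1O[C@@H]1c1c(OC)c(OCc2ccccc2)c(OC)cc1C1(CC)OCCO1
F3 | step 8 | 5-bromo-2-(benzyloxy)-1,3-dimethoxybenzene | COc1cc(Br)cc(OC)c1OCc1ccccc1
F4 | step 8 | [4-(benzyloxy)-3,5-dimethoxyphenyl]magnesium bromide | COc1cc([Mg]Br)cc(OC)c1OCc1ccccc1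
F5 | step 10 | N,N-dimethylhydrazone of hydroxy ketone 14 | CCC(=NN(C)C)c1cc(OC)c(OCc2ccccc2)c(OC)c1[C@H](c1cc(OC)c(OCc2ccccc2)c(OC)c1)[C@@H](C)O
F6 | step 10 | hydrazone mesylate (methanesulfonate of F5) | CCC(=NN(C)C)c1cc(OC)c(OCc2ccccc2)c(OC)c1[C@H](c1cc(OC)c(OCc2ccccc2)c(OC)c1)[C@@H](C)OS(C)(=O)=O
F7 | step 10 | lithium aza-enolate of the hydrazone mesylate | CC=C([N-]N(C)C)c1cc(OC)c(OCc2ccccc2)c(OC)c1[C@H](c1cc(OC)c(OCc2ccccc2)c(OC)c1)[C@@H](C)OS(C)(=O)=O.[Li+]
F8 | step 10 | N,N-dimethylhydrazone of tetralone 17 | COc1cc([C@H]2c3c(cc(OC)c(OCc4ccccc4)c3OC)C(=NN(C)C)C(C)[C@H]2C)cc(OC)c1OCc1ccccc1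
F9 | step 13 | (3S,4S)-6-hydroxy-4-(4-hydroxy-3,5-dimethoxyphenyl)-5,7-dimethoxy-2,3-dimethyl-3,4-dihydronaphthalen-1(2H)-one | COc1cc([C@H]2c3c(cc(OC)c(O)c3OC)C(=O)C(C)[C@H]2C)cc(OC)c1O
F10 | step 13 | (3S,4S)-4-(4-hydroxy-3,5-dimethoxyphenyl)-5,7-dimethoxy-2,3-dimethyl-1,2,3,4-tetrahydronaphthalene-1,6-diol | COc1cc([C@H]2c3c(cc(OC)c(O)c3OC)C(O)C(C)[C@H]2C)cc(OC)c1O
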